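**Retrosynthetic overview**

1. Numbering: C1 (ether carbon bearing the guaiacyl ring), O2, C3H2, C4, C5 (ring-fusion carbons, C5 alpha to C6=O), O7, C8 (lactone carbon bearing the syringyl ring). The strategy rests on the tetrahydrofuran ring C1–O2–C3–C4–C5: its O2–C3–C4 segment with a one-carbon branch on C4 (the future C8) is an oxy-allyl unit, and its C1–C5 segment, benzylic at C1 and carboxylated at C5 (C6), is an arylidene malonate.
2. Endgame: phenol silyl ethers off; C5–CO2Me to C5–H (Krapcho, cis fusion enforced); lactone C6–O7 and C8–H from hydride addition to a C8 aryl ketone (1,2-induction from C4) and closure onto the cis ester.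
3. C8–aryl bond by acyl Negishi coupling of the C8 acid chloride with the syringyl zinc reagent; the C8 carboxyl comes from the vinyl group by ozonolysis and Pinnick oxidation.
4. Key disconnection: C1–O2 and C4–C5, back to the vanillin-derived benzylidene malonate and vinylethylene carbonate through an alkoxide-bearing pi-allyl palladium zwitterion. The catalyst sets C4, C1 follows in the ring closure, and C8 and C5 follow from C4.
5. Ring order: tetrahydrofuran first (step 3), gamma-lactone second (step 8).

Key step: step 3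

Assumption: the sense of induction of the phosphoramidite on this substrate cannot be assigned in advance, so the route is written with the (S)-BINOL-derived phosphoramidite of bis[(R)-1-phenylethyl]amine, (S,R,R)-L, and its antipode is used instead if a preliminary screen shows that the antipode delivers the (2R,4R) cycloadduct.

**Route**

Step 1
Reactants: 1 vanillin
Product: 2 3-methoxy-4-(triisopropylsilyloxy)benzaldehyde
Conditions: TIPSCl, imidazole, DMF, rt
Reagents that add atoms: triisopropylsilyl chloride, CC(C)[Si](Cl)(C(C)C)C(C)C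
Why: Silylation of a phenol with a silyl chloride and imidazole; the triisopropylsilyl ether is chosen because it has to survive alkoxide, hydride and hot chloride in wet DMSO later in the route.

Step 2
Reactants: 2 3-methoxy-4-(triisopropylsilyloxy)benzaldehyde; 3 dimethyl malonate
Product: 4 dimethyl 2-[3-methoxy-4-(triisopropylsilyloxy)benzylidene]malonate
Conditions: piperidine (0.1 equiv), AcOH (0.1 equiv), toluene, reflux, Dean–Stark
Reagents that add atoms: none
Why: Knoevenagel condensation under piperidinium acetate catalysis with azeotropic removal of water; the symmetrical malonate gives a single alkene and no stereocentre is formed.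

Step 3
Reactants: 4 dimethyl 2-[3-methoxy-4-(triisopropylsilyloxy)benzylidene]malonate; 5 4-vinyl-1,3-dioxolan-2-one (racemic)
Product: 6 dimethyl (2R,4R)-2-[3-methoxy-4-(triisopropylsilyloxy)phenyl]-4-vinyltetrahydrofuran-3,3-dicarboxylate (aryl and vinyl trans)
Conditions: Pd2(dba)3·CHCl3 (2.5 mol %), (S,R,R)-L (10 mol %), 5 (1.5 equiv), THF, 0 °C → rt
Reagents that add atoms: none
Why: Zerovalent palladium ionises the allylic C–O bond of 5, CO2 is lost, and the resulting alkoxide-bearing pi-allyl complex of divalent palladium adds through oxygen to the benzylidene carbon of 4 (C1–O2), after which the malonate carbanion attacks the internal allyl carbon (C4–C5) and releases the catalyst. The closest known reaction type is the palladium-catalysed decarboxylative [3+2] cycloaddition of vinylethylene carbonates or vinyl epoxides with electron-poor alkenes, an oxa-Michael and Tsuji–Trost allylic alkylation cascade. The tetrahydrofuran ring closes by 5-exo attack of the stabilised carbanion on the allyl unit, anti to palladium, which leaves the vinyl group exocyclic; attack at the terminal carbon would need a seven-membered ring. C4 is controlled by the chiral ligand, because the diastereomeric pi-allyl complexes from both enantiomers of 5 interconvert by pi–sigma–pi isomerisation faster than the ring closes. C1 is set relative to C4 in the ring closure, because the oxa-Michael addition is reversible and the transition state that keeps the aryl group away from the ligated allyl unit, trans to the vinyl group, should be the lower one. The step needs branched regiochemistry, the 2,4-trans relationship and the (4R) configuration, and the geminal diester secures them by activating the alkene toward alkoxide while making the adduct a soft, reversibly formed carbanion.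

Step 4
Reactants: 6 dimethyl (2R,4R)-2-[3-methoxy-4-(triisopropylsilyloxy)phenyl]-4-vinyltetrahydrofuran-3,3-dicarboxylate
Product: 8 dimethyl (2R,4R)-4-formyl-2-[3-methoxy-4-(triisopropylsilyloxy)phenyl]tetrahydrofuran-3,3-dicarboxylate, via ozonide 7 (not isolated)
Conditions: O3, CH2Cl2, −78 °C (Sudan Red 7B end point); PPh3, −78 °C → rt
Reagents that add atoms: ozone, [O-][O+]=O
Why: Ozonolysis with reductive work-up (Criegee mechanism); the terminal alkene reacts far faster than the silyloxy arene when the dye marks the end point, and the neutral phosphine work-up should leave the enolisable C4 centre untouched.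

Step 5
Reactants: 8 dimethyl (2R,4R)-4-formyl-2-[3-methoxy-4-(triisopropylsilyloxy)phenyl]tetrahydrofuran-3,3-dicarboxylate
Product: 9 (3R,5R)-4,4-bis(methoxycarbonyl)-5-[3-methoxy-4-(triisopropylsilyloxy)phenyl]tetrahydrofuran-3-carboxylic acid
Conditions: NaClO2, NaH2PO4, 2-methylbut-2-ene, t-BuOH/H2O, 0 °C → rt
Reagents that add atoms: sodium chlorite, [Na+].[O-]Cl=O
Why: Pinnick oxidation in phosphate buffer, where the alkene scavenger intercepts hypochlorous acid before it can chlorinate the electron-rich arene and the mildly acidic medium should not epimerise C4.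

Step 6
Reactants: 10 4-bromo-2,6-dimethoxyphenol
Product: 11 (4-bromo-2,6-dimethoxyphenoxy)triisopropylsilane
Conditions: TIPSOTf, 2,6-lutidine, CH2Cl2, 0 °C → rt
Reagents that add atoms: triisopropylsilyl trifluoromethanesulfonate, CC(C)[Si](OS(=O)(=O)C(F)(F)F)(C(C)C)C(C)C
Why: Silylation of a phenol flanked by two methoxy groups, for which the silyl triflate with a hindered pyridine base is the reliable reagent pair.

Step 7
Reactants: 9 (3R,5R)-4,4-bis(methoxycarbonyl)-5-[3-methoxy-4-(triisopropylsilyloxy)phenyl]tetrahydrofuran-3-carboxylic acid; 11 (4-bromo-2,6-dimethoxyphenoxy)triisopropylsilane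
Product: 15 dimethyl (2R,4R)-4-[3,5-dimethoxy-4-(triisopropylsilyloxy)benzoyl]-2-[3-methoxy-4-(triisopropylsilyloxy)phenyl]tetrahydrofuran-3,3-dicarboxylate, via acid chloride 12 (not isolated), via aryllithium 13 (not isolated), via arylzinc chloride 14 (not isolated)
Conditions: 9, Me2C=C(Cl)NMe2, CH2Cl2, 0 °C → rt, evaporate; 11, n-BuLi, THF, −78 °C, then ZnCl2, −78 → 0 °C; combine, Pd(PPh3)4 (5 mol %), THF, 0 °C → rt
Reagents that add atoms: none
Why: Negishi acylation, in which the acid chloride is made under neutral conditions with the chloroenamine, zerovalent palladium inserts into the C–Cl bond and the arylzinc transmetalates; the zinc reagent ignores the methyl esters and is too weakly basic to enolise C4, so its configuration should be kept.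

Step 8
Reactants: 15 dimethyl (2R,4R)-4-[3,5-dimethoxy-4-(triisopropylsilyloxy)benzoyl]-2-[3-methoxy-4-(triisopropylsilyloxy)phenyl]tetrahydrofuran-3,3-dicarboxylate
Product: 17 methyl (1S,4S,5R,8R)-4-[3,5-dimethoxy-4-(triisopropylsilyloxy)phenyl]-8-[3-methoxy-4-(triisopropylsilyloxy)phenyl]-2-oxo-3,7-dioxabicyclo[3.3.0]octane-1-carboxylate (cis-fused and both aryl groups exo), via lithium alkoxide 16 (not isolated)
Conditions: LiBH(s-Bu)3 (L-Selectride, 1.2 equiv), THF, −78 °C → rt; aq NH4Cl
Reagents that add atoms: none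
Why: Felkin–Anh-controlled reduction of an alpha-chiral aryl ketone by a bulky borohydride followed by intramolecular acyl substitution: with the C4–H bond eclipsing the aryl ring the carbonyl faces are flanked by the C3 methylene and by the quaternary C5, hydride should enter past C3 and anti to C5 to give the (S)-configured C8 alkoxide 16, and this closes the gamma-lactone on the only ester it can reach, the one cis to it on C5, which fixes C5 as the cis ring fusion.

Step 9
Reactants: 17 methyl (1S,4S,5R,8R)-4-[3,5-dimethoxy-4-(triisopropylsilyloxy)phenyl]-8-[3-methoxy-4-(triisopropylsilyloxy)phenyl]-2-oxo-3,7-dioxabicyclo[3.3.0]octane-1-carboxylate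
Product: 19 (1S,4S,5R,8S)-4-[3,5-dimethoxy-4-(triisopropylsilyloxy)phenyl]-8-[3-methoxy-4-(triisopropylsilyloxy)phenyl]-3,7-dioxabicyclo[3.3.0]octan-2-one, via lithium carboxylate 18 (not isolated)
Conditions: LiCl (5 equiv), H2O (5 equiv), DMSO, 140 °C
Reagents that add atoms: none
Why: Krapcho demethoxycarbonylation, in which chloride removes the ester methyl group by SN2 attack, the malonate-type carboxylate loses CO2 and the lactone enolate can only be protonated to the cis-fused bicycle, which sets C5–H, while ring opening of the enolate by loss of O2 from C1 would be a disfavoured reverse 5-endo process and C1, C4 and C8 stay as they are.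

Step 10
Reactants: 19 (1S,4S,5R,8S)-4-[3,5-dimethoxy-4-(triisopropylsilyloxy)phenyl]-8-[3-methoxy-4-(triisopropylsilyloxy)phenyl]-3,7-dioxabicyclo[3.3.0]octan-2-one
Product: 20 (1S,4S,5R,8S)-4-(4-hydroxy-3,5-dimethoxyphenyl)-8-(4-hydroxy-3-methoxyphenyl)-3,7-dioxabicyclo[3.3.0]octan-2-one (CNP0142585.1)
Conditions: Bu4NF, AcOH (1:1, 3 equiv), THF, 0 °C → rt
Reagents that add atoms: none
Why: Fluoride cleavage of both aryl silyl ethers, buffered with acetic acid so that no free phenoxide is present that could expel the benzylic lactone oxygen as a quinone methide and scramble C8.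

**Compound list**

1 | vanillin (4-hydroxy-3-methoxybenzaldehyde) | COc1cc(C=O)ccc1O | starting material
2 | 3-methoxy-4-(triisopropylsilyloxy)benzaldehyde | COc1cc(C=O)ccc1O[Si](C(C)C)(C(C)C)C(C)C | intermediate
3 | dimethyl malonate | COC(=O)CC(=O)OC | starting material
4 | dimethyl 2-[3-methoxy-4-(triisopropylsilyloxy)benzylidene]malonate | COC(=O)C(=Cc1ccc(O[Si](C(C)C)(C(C)C)C(C)C)c(OC)c1)C(=O)OC | intermediate
5 | 4-vinyl-1,3-dioxolan-2-one (vinylethylene carbonate, racemic) | C=CC1COC(=O)O1 | starting material
6 | dimethyl (2R,4R)-2-[3-methoxy-4-(triisopropylsilyloxy)phenyl]-4-vinyltetrahydrofuran-3,3-dicarboxylate (aryl and vinyl trans) | COc1cc([C@H]2OC[C@H](C=C)C2(C(=O)OC)C(=O)OC)ccc1O[Si](C(C)C)(C(C)C)C(C)C | intermediate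
7 | dimethyl (2R,4R)-2-[3-methoxy-4-(triisopropylsilyloxy)phenyl]-4-(1,2,4-trioxolan-3-yl)tetrahydrofuran-3,3-dicarboxylate (ozonide, both epimers at the trioxolane carbon) | COc1cc([C@H]2OC[C@H](C3OCOO3)C2(C(=O)OC)C(=O)OC)ccc1O[Si](C(C)C)(C(C)C)C(C)C | intermediate
8 | dimethyl (2R,4R)-4-formyl-2-[3-methoxy-4-(triisopropylsilyloxy)phenyl]tetrahydrofuran-3,3-dicarboxylate | COc1cc([C@H]2OC[C@H](C=O)C2(C(=O)OC)C(=O)OC)ccc1O[Si](C(C)C)(C(C)C)C(C)C | intermediate
9 | (3R,5R)-4,4-bis(methoxycarbonyl)-5-[3-methoxy-4-(triisopropylsilyloxy)phenyl]tetrahydrofuran-3-carboxylic acid | COc1cc([C@H]2OC[C@H](C(=O)O)C2(C(=O)OC)C(=O)OC)ccc1O[Si](C(C)C)(C(C)C)C(C)C | intermediate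
10 | 4-bromo-2,6-dimethoxyphenol | COc1cc(Br)cc(OC)c1O | starting material
11 | (4-bromo-2,6-dimethoxyphenoxy)triisopropylsilane | COc1cc(Br)cc(OC)c1O[Si](C(C)C)(C(C)C)C(C)C | intermediate
12 | (3R,5R)-4,4-bis(methoxycarbonyl)-5-[3-methoxy-4-(triisopropylsilyloxy)phenyl]tetrahydrofuran-3-carbonyl chloride | COc1cc([C@H]2OC[C@H](C(=O)Cl)C2(C(=O)OC)C(=O)OC)ccc1O[Si](C(C)C)(C(C)C)C(C)C | intermediate
13 | [3,5-dimethoxy-4-(triisopropylsilyloxy)phenyl]lithium | COc1cc([Li])cc(OC)c1O[Si](C(C)C)(C(C)C)C(C)C | intermediate
14 | [3,5-dimethoxy-4-(triisopropylsilyloxy)phenyl]zinc chloride | COc1cc([Zn]Cl)cc(OC)c1O[Si](C(C)C)(C(C)C)C(C)C | intermediate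
15 | dimethyl (2R,4R)-4-[3,5-dimethoxy-4-(triisopropylsilyloxy)benzoyl]-2-[3-methoxy-4-(triisopropylsilyloxy)phenyl]tetrahydrofuran-3,3-dicarboxylate | COc1cc([C@H]2OC[C@H](C(=O)c3cc(OC)c(O[Si](C(C)C)(C(C)C)C(C)C)c(OC)c3)C2(C(=O)OC)C(=O)OC)ccc1O[Si](C(C)C)(C(C)C)C(C)C | intermediate
16 | lithium alkoxide of dimethyl (2R,4R)-4-[(S)-[3,5-dimethoxy-4-(triisopropylsilyloxy)phenyl](hydroxy)methyl]-2-[3-methoxy-4-(triisopropylsilyloxy)phenyl]tetrahydrofuran-3,3-dicarboxylate | COc1cc([C@H]2OC[C@H]([C@H]([O-])c3cc(OC)c(O[Si](C(C)C)(C(C)C)C(C)C)c(OC)c3)C2(C(=O)OC)C(=O)OC)ccc1O[Si](C(C)C)(C(C)C)C(C)C.[Li+] | intermediate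
17 | methyl (1S,4S,5R,8R)-4-[3,5-dimethoxy-4-(triisopropylsilyloxy)phenyl]-8-[3-methoxy-4-(triisopropylsilyloxy)phenyl]-2-oxo-3,7-dioxabicyclo[3.3.0]octane-1-carboxylate | COc1cc([C@H]2OC[C@H]3[C@]2(C(=O)OC)C(=O)O[C@@H]3c2cc(OC)c(O[Si](C(C)C)(C(C)C)C(C)C)c(OC)c2)ccc1O[Si](C(C)C)(C(C)C)C(C)C | intermediate
18 | lithium (1S,4S,5R,8R)-4-[3,5-dimethoxy-4-(triisopropylsilyloxy)phenyl]-8-[3-methoxy-4-(triisopropylsilyloxy)phenyl]-2-oxo-3,7-dioxabicyclo[3.3.0]octane-1-carboxylate | COc1cc([C@H]2OC[C@H]3[C@]2(C(=O)[O-])C(=O)O[C@@H]3c2cc(OC)c(O[Si](C(C)C)(C(C)C)C(C)C)c(OC)c2)ccc1O[Si](C(C)C)(C(C)C)C(C)C.[Li+] | intermediate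
19 | (1S,4S,5R,8S)-4-[3,5-dimethoxy-4-(triisopropylsilyloxy)phenyl]-8-[3-methoxy-4-(triisopropylsilyloxy)phenyl]-3,7-dioxabicyclo[3.3.0]octan-2-one (the change of the C8 descriptor against 17 is a priority change only) | COc1cc([C@H]2OC[C@H]3[C@@H]2C(=O)O[C@@H]3c2cc(OC)c(O[Si](C(C)C)(C(C)C)C(C)C)c(OC)c2)ccc1O[Si](C(C)C)(C(C)C)C(C)C | intermediate
20 | (1S,4S,5R,8S)-4-(4-hydroxy-3,5-dimethoxyphenyl)-8-(4-hydroxy-3-methoxyphenyl)-3,7-dioxabicyclo[3.3.0]octan-2-one | COc1cc([C@H]2OC[C@H]3[C@@H]2C(=O)O[C@@H]3c2cc(OC)c(O)c(OC)c2)ccc1O | target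

**Step count**

Total steps: 10. Longest linear sequence: 9 steps (steps 1, 2, 3, 4, 5, 7, 8, 9, 10 from vanillin); step 6 is a one-step side branch.

**Steps most likely to fail**

Step 3. Addition of the alkoxide to an electron-rich benzylidene malonate may be so reversible that the zwitterion is consumed by self-reaction before the ring closes, or the ring closure may become slow enough for enantio- and diastereocontrol to erode. The fallback changes the acceptor and sets out from 2. Knoevenagel condensation of 2 with 2,2-dimethyl-1,3-dioxane-4,6-dione (piperidinium acetate, EtOH, rt) should give the far more electrophilic 5-[3-methoxy-4-(triisopropylsilyloxy)benzylidene]-2,2-dimethyl-1,3-dioxane-4,6-dione F1. The same Pd2(dba)3·CHCl3 and phosphoramidite system with 5 should then give the spirocyclic adduct (1R,4R)-1-[3-methoxy-4-(triisopropylsilyloxy)phenyl]-8,8-dimethyl-4-vinyl-2,7,9-trioxaspiro[4.5]decane-6,10-dione F2. NaOMe in MeOH at 0 °C should open the dioxanedione with loss of acetone to the half ester (2R,4R)-3-(methoxycarbonyl)-2-[3-methoxy-4-(triisopropylsilyloxy)phenyl]-4-vinyltetrahydrofuran-3-carboxylic acid F3, and esterification with Me3SiCHN2 comes back to the route at 6.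

Step 8. Hydride may be delivered to the other carbonyl face, for instance through a chelate between the ketone and the cis ester, or with low facial preference, which would give the lactone with the syringyl group endo. The fallback reverses the roles of hydride and aryl at C8 and sets out from aldehyde 8 and bromide 11, so that the same facial bias installs the aryl group where hydrogen went. Magnesium insertion into 11 (Mg, THF) should give [3,5-dimethoxy-4-(triisopropylsilyloxy)phenyl]magnesium bromide F4. Its addition to 8 at −78 °C in THF should give the bromomagnesium alkoxide of dimethyl (2R,4R)-4-[(S)-[3,5-dimethoxy-4-(triisopropylsilyloxy)phenyl](hydroxy)methyl]-2-[3-methoxy-4-(triisopropylsilyloxy)phenyl]tetrahydrofuran-3,3-dicarboxylate F5, which lactonises on warming and comes back at 17. The two C8-epimeric lactones are diastereomers, so whichever order of bond formation gives more of 17 can be adopted; this detour also saves steps 5 and 7.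

Step 9. The triisopropylsilyl groups may be lost in hot wet DMSO as the medium turns basic, and the phenoxide so formed may open the benzylic lactone through a quinone methide and scramble C8. The fallback separates dealkylation from decarboxylation, keeps both below 100 °C and sets out from 17. LiI in refluxing EtOAc should remove the ester methyl group by SN2 attack under anhydrous, non-basic conditions and give the lithium carboxylate 18. Cold dilute citric acid should give the free acid (1S,4S,5R,8R)-4-[3,5-dimethoxy-4-(triisopropylsilyloxy)phenyl]-8-[3-methoxy-4-(triisopropylsilyloxy)phenyl]-2-oxo-3,7-dioxabicyclo[3.3.0]octane-1-carboxylic acid F6, and warming in toluene at 80–90 °C should decarboxylate it and come back at 19.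

**Further compounds**

F1 | step 3 | 5-[3-methoxy-4-(triisopropylsilyloxy)benzylidene]-2,2-dimethyl-1,3-dioxane-4,6-dione | COc1cc(C=C2C(=O)OC(C)(C)OC2=O)ccc1O[Si](C(C)C)(C(C)C)C(C)C
F2 | step 3 | (1R,4R)-1-[3-methoxy-4-(triisopropylsilyloxy)phenyl]-8,8-dimethyl-4-vinyl-2,7,9-trioxaspiro[4.5]decane-6,10-dione | COc1cc([C@H]2OC[C@H](C=C)C23C(=O)OC(C)(C)OC3=O)ccc1O[Si](C(C)C)(C(C)C)C(C)C
F3 | step 3 | (2R,4R)-3-(methoxycarbonyl)-2-[3-methoxy-4-(triisopropylsilyloxy)phenyl]-4-vinyltetrahydrofuran-3-carboxylic acid (both epimers at C3) | COc1cc([C@H]2OC[C@H](C=C)C2(C(=O)O)C(=O)OC)ccc1O[Si](C(C)C)(C(C)C)C(C)C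
F4 | step 8 | [3,5-dimethoxy-4-(triisopropylsilyloxy)phenyl]magnesium bromide | COc1cc([Mg]Br)cc(OC)c1O[Si](C(C)C)(C(C)C)C(C)C
F5 | step 8 | bromomagnesium alkoxide of dimethyl (2R,4R)-4-[(S)-[3,5-dimethoxy-4-(triisopropylsilyloxy)phenyl](hydroxy)methyl]-2-[3-methoxy-4-(triisopropylsilyloxy)phenyl]tetrahydrofuran-3,3-dicarboxylate | COc1cc([C@H]2OC[C@H]([C@H](O[Mg]Br)c3cc(OC)c(O[Si](C(C)C)(C(C)C)C(C)C)c(OC)c3)C2(C(=O)OC)C(=O)OC)ccc1O[Si](C(C)C)(C(C)C)C(C)C
F6 | step 9 | (1S,4S,5R,8R)-4-[3,5-dimethoxy-4-(triisopropylsilyloxy)phenyl]-8-[3-methoxy-4-(triisopropylsilyloxy)phenyl]-2-oxo-3,7-dioxabicyclo[3.3.0]octane-1-carboxylic acid | COc1cc([C@H]2OC[C@H]3[C@]2(C(=O)O)C(=O)O[C@@H]3c2cc(OC)c(O[Si](C(C)C)(C(C)C)C(C)C)c(OC)c2)ccc1O[Si](C(C)C)(C(C)C)C(C)C
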